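Numbering (labdane): C4 bears CH3 (α) and CO2Me (β, C19). C5 is the ring-fusion CH, C8 carries =CH2 (C17), C9 carries the chain C11–C12 to the butenolide C13–C16, and C10 carries the aldehyde C20. C20 defines the β face.
Cuts: C20 CHO ⇒ CH2OPMB; C8=C17 ⇒ C8 ketone ⇒ C8 carbinol; C12–C13 (B-alkyl Suzuki) and C11=C12 (Wittig) ⇒ C11 carboxyl; C9–C10 ([3,3] shift, ring B reopens to a δ-lactone); C6–C7 (vinylogous aldol); C5–C6 and C10–C20 ⇒ a 2-methyl-2-carbomethoxycyclohexanone.
Enabling feature: quaternary C10 is bonded to C9, C9 carries C11 (which can be a carboxyl carbon), and C6 is linked to C10 through C5. With oxygen on C6 and a C5=C10 alkene in ring A, the atoms C9=C11–O–C6–C5=C10 form a Claisen array inside a lactone ring made of C6, C7, C8, C9, C11 and O.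
Forward order: ring A comes from the starting ketone, the lactone ring is built on C5, ring B arises in the key step as the lactone ring opens, and the butenolide ring is coupled on ready-made.
Stereochemistry: C4 comes from asymmetric phase-transfer methylation. C6 (catalytic asymmetric aldol) and C8 (syn reduction directed by C6) are temporary centres. C10 comes from suprafacial transfer from C6, C5 from hydroxyl-directed hydrogenation, and C9 from equilibration next to the C8 ketone.

Key step: step 11

Assumption: the facial sense of the chiral catalyst in step 7 is assigned by analogy with simpler enals; if it runs the other way, the mirror-image catalyst is taken. In step 1 whichever catalyst enantiomer delivers the drawn product is used.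
Abbreviations: PMB = 4-methoxybenzyl, TBS = tert-butyldimethylsilyl, TMS = trimethylsilyl, DMP = Dess–Martin periodinane.

Step 1
Reactants: 1 methyl 2-oxocyclohexane-1-carboxylate
Product: 2 methyl (1S)-1-methyl-2-oxocyclohexane-1-carboxylate
Conditions: MeI, K2CO3, homochiral N-spiro bis(binaphthyl)ammonium bromide carrying 3,4,5-trifluorophenyl groups (1 mol %, of the sense that gives (1S)-2), toluene, −20 °C
Reagents that add atoms: iodomethane, CI
Why: Asymmetric phase-transfer C-alkylation of a cyclic β-keto ester, in which the chiral ammonium enolate ion pair exposes one face to MeI and so sets quaternary C4 as S, while any minor enantiomer is shed later as a diastereomer once C6 is in place.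

Step 2
Reactants: 2 methyl (1S)-1-methyl-2-oxocyclohexane-1-carboxylate
Product: 4 methyl (1R)-2-bromo-3-formyl-1-methylcyclohex-2-ene-1-carboxylate, via iminium bromide 3 (not isolated)
Conditions: PBr3, DMF, CHCl3, 0 to 70 °C; then ice–water
Reagents that add atoms: N,N-dimethylformamide, CN(C)C=O; phosphorus tribromide, BrP(Br)Br; water, O
Why: Vilsmeier–Haack–Arnold bromoformylation, in which the ketone can enolise only towards C10, so the bromoiminium reagent forms C10–C20 there and turns the C5 carbonyl into a vinyl bromide, which avoids a β-alkoxy ketone enolate that would eliminate.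

Step 3
Reactants: 4 methyl (1R)-2-bromo-3-formyl-1-methylcyclohex-2-ene-1-carboxylate
Product: 5 methyl (1R)-2-bromo-3-(hydroxymethyl)-1-methylcyclohex-2-ene-1-carboxylate
Conditions: NaBH4, MeOH, 0 °C
Reagents that add atoms: none
Why: Borohydride 1,2-reduction of the aldehyde is far faster than attack on the hindered tertiary ester or on the fully substituted bromoalkene.

Step 4
Reactants: 5 methyl (1R)-2-bromo-3-(hydroxymethyl)-1-methylcyclohex-2-ene-1-carboxylate; 6 4-methoxybenzyl chloride
Product: 7 methyl (1R)-2-bromo-3-{[(4-methoxybenzyl)oxy]methyl}-1-methylcyclohex-2-ene-1-carboxylate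
Conditions: NaH, n-Bu4NI (cat.), THF–DMF, 0 °C to rt
Reagents that add atoms: none
Why: Williamson etherification, which is safe because C20 and C4 stand trans on the ring alkene so the alkoxide cannot lactonise onto the C19 ester, and which installs a group that later comes off under neutral oxidative conditions.

Step 5
Reactants: 7 methyl (1R)-2-bromo-3-{[(4-methoxybenzyl)oxy]methyl}-1-methylcyclohex-2-ene-1-carboxylate
Product: 8 methyl (1S)-2-formyl-3-{[(4-methoxybenzyl)oxy]methyl}-1-methylcyclohex-2-ene-1-carboxylate
Conditions: Pd(OAc)2 (3 mol %), P(1-adamantyl)2(n-Bu) (9 mol %), TMEDA, CO/H2 (1:1, 10 bar), toluene, 100 °C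
Reagents that add atoms: carbon monoxide, [C-]#[O+]
Why: Palladium-catalysed reductive carbonylation (formylation) of a vinyl bromide with synthesis gas, where the bulky electron-rich phosphine drives oxidative addition into the crowded C5–Br bond and the ester is left alone, unlike in a halogen–lithium exchange.

Step 6
Reactants: 9 2,2,6-trimethyl-4H-1,3-dioxin-4-one
Product: 10 [(2,2-dimethyl-4-methylidene-4H-1,3-dioxin-6-yl)oxy]trimethylsilane
Conditions: LiN(i-Pr)2, THF, −78 °C; Me3SiCl
Reagents that add atoms: chlorotrimethylsilane, C[Si](C)(C)Cl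
Why: Kinetic γ-deprotonation of the dioxinone and O-silylation give the cross-conjugated silyl dienol ether, the standard masked acetoacetate γ-nucleophile.

Step 7
Reactants: 8 methyl (1S)-2-formyl-3-{[(4-methoxybenzyl)oxy]methyl}-1-methylcyclohex-2-ene-1-carboxylate; 10 [(2,2-dimethyl-4-methylidene-4H-1,3-dioxin-6-yl)oxy]trimethylsilane
Product: 12 (6S)-hydroxy dioxinone aldol adduct, via trimethylsilyl ether 11 (not isolated)
Conditions: Cu(OTf)2 (5 mol %), (R)-Tol-BINAP (5.5 mol %), (n-Bu4N)[Ph3SiF2] (10 mol %), THF, −78 °C; then 1 M HCl, THF, 0 °C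
Reagents that add atoms: none
Why: Catalytic enantioselective vinylogous Mukaiyama aldol addition through a chiral bisphosphine copper dienolate, a process at its best with conjugated aldehydes, in which only the γ-carbon of 10 reacts (C6–C7) and the catalyst chooses the aldehyde face and sets C6 as S.

Step 8
Reactants: 12 (6S)-hydroxy dioxinone aldol adduct
Product: 14 (6S)-δ-hydroxy-β-keto methyl ester, via acylketene 13 (not isolated)
Conditions: MeOH–toluene (1:1), sealed tube, 110 °C
Reagents that add atoms: methanol, CO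
Why: Thermal retro-[4+2] loss of acetone from the dioxinone gives acylketene 13, which the large excess of methanol captures faster than the crowded C6 hydroxyl can.

Step 9
Reactants: 14 (6S)-δ-hydroxy-β-keto methyl ester
Product: 15 (6S;8R)-syn-dihydroxy methyl ester
Conditions: Et2BOMe, THF–MeOH (4:1), −78 °C; NaBH4; then repeated evaporation from MeOH
Reagents that add atoms: none
Why: Narasaka–Prasad reduction, in which the diethylboron chelate that links the C6 oxygen and the C8 ketone takes external hydride axially and gives the syn-1,3-diol, so that C6 sets C8 as R.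

Step 10
Reactants: 15 (6S;8R)-syn-dihydroxy methyl ester
Product: 17 trans-(4R;6S)-4-hydroxy-δ-lactone, via dihydroxy acid 16 (not isolated)
Conditions: LiOH, THF–H2O, 0 °C; 1 M HCl to pH 4; toluene, 4 Å sieves, 90 °C
Reagents that add atoms: none
Why: Selective saponification of the open C11 ester (the neopentyl-type C19 ester is inert at 0 °C) and thermal lactonisation of 16, as practised for 3,5-dihydroxy acids, close the δ-lactone without strong acid that would ionise the allylic C6–O bond, and the syn-diol maps onto the trans-4,6-lactone.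

Step 11
Reactants: 17 trans-(4R;6S)-4-hydroxy-δ-lactone
Product: 21 octalin acid (Δ5; 4β-CO2Me; 8α-OTBS; 9α-CO2H; 10β-CH2OPMB), via dilithium alkoxide enolate 18 (not isolated), via bis-silyl ketene acetal 19 (not isolated), via silyl ester 20 (not isolated)
Conditions: LiN(i-Pr)2 (2.4 equiv), THF, −78 to −40 °C; t-BuMe2SiCl (3 equiv), DMPU, −78 °C to rt; toluene, 110 °C; then AcOH–THF–H2O, rt
Reagents that add atoms: tert-butyldimethylsilyl chloride, CC(C)(C)[Si](C)(C)Cl
Why: Two equivalents of LiN(i-Pr)2 convert 17 into the alkoxide enolate 18, whose C8 oxygen is an oxide and cannot leave, so the E1cB loss that threatens the enolate of a 4-silyloxy lactone with an axial C8–O bond is shut off until t-BuMe2SiCl has capped both oxygens to give the neutral ketene acetal 19. On heating, 19 undergoes the concerted [3,3] shift across C9=C11–O–C6–C5=C10 (C9–C10 forms, O–C6 breaks, C5=C6 appears), which is the Ireland–Claisen rearrangement in its known lactone-to-cycloalkene form for 6-alkenyl δ-lactones, applied here to a fully substituted alkene terminus. Ring B (C5, C6, C7, C8, C9, C10) closes through this sigmatropic C9–C10 bond formation in the boat-like, bicyclo[2.2.2]octane-shaped transition state that the C7–C8 bridge enforces, while the lactone ring opens and its oxygen departs into the C11 silyl carboxylate 20, which mild hydrolysis turns into 21. C10 is controlled by (6S)-C6: the shift is suprafacial and C7 must turn inward to give a cis ring alkene, so C9 can reach only the α face of C5=C10, C20 is pushed to the β face, and attack on the other face would require a trans-cyclohexene. C9 is controlled by the boat and by the fixed ketene acetal geometry (C8 cis to the ring oxygen), which place C11 on the α face, trans to C20 and cis to the 8α-silyloxy group, a setting that is used in step 13 and corrected in step 20. The step needs O-silylation to outrun elimination and C-silylation, which the dianion and DMPU secure, and it needs room for C8 to pass under C20, which the trans-4,6-lactone secures because its silyloxy group points away from ring A and the α face of ring A carries only the C4 methyl group.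

Step 12
Reactants: 21 octalin acid (Δ5; 4β-CO2Me; 8α-OTBS; 9α-CO2H; 10β-CH2OPMB)
Product: 22 octalin alcohol (Δ5; 9α-CH2OH)
Conditions: BH3·THF, THF, 0 °C to rt; then MeOH–H2O
Reagents that add atoms: none
Why: Borane reduces the free carboxylic acid through its acyloxyborane much faster than it attacks the C19 ester or hydroborates an alkene flanked by two quaternary carbons, and it delivers the 9α-CH2OH handle needed next.

Step 13
Reactants: 22 octalin alcohol (Δ5; 9α-CH2OH)
Product: 23 trans-decalin alcohol (5α-H; 9α-CH2OH)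
Conditions: [Ir(cod)(PCy3)(py)]PF6 (10 mol %), H2 (50 bar), CH2Cl2, rt
Reagents that add atoms: none
Why: Hydroxyl-directed homogeneous hydrogenation, in which the cationic iridium catalyst binds the 9α-CH2OH group lying 1,3-diaxial to C5 and delivers H2 to the α face, the face that is also free of the axial C19 and C20 groups, so that 5α-H and the trans ring fusion result and the PMB ether survives.

Step 14
Reactants: 23 trans-decalin alcohol (5α-H; 9α-CH2OH)
Product: 24 9α-carbaldehyde
Conditions: DMP, CH2Cl2, 0 °C to rt
Reagents that add atoms: none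
Why: Dess–Martin oxidation stops at the aldehyde and brings in no base that could eliminate the β-silyloxy group.

Step 15
Reactants: 24 9α-carbaldehyde
Product: 25 9α-vinyl decalin
Conditions: Ph3PCH3Br, KN(SiMe3)2, THF, 0 °C; then 24, −78 to 0 °C
Reagents that add atoms: methyltriphenylphosphonium bromide, C[P+](c1ccccc1)(c1ccccc1)c1ccccc1.[Br-]
Why: Wittig methylenation with the small unstabilised ylide forms C11=C12 even at a neopentyl-type aldehyde, and any partial epimerisation at C9 is harmless because that centre is equilibrated in step 20.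

Step 16
Reactants: 26 furan-2(5H)-one
Product: 28 3-bromofuran-2(5H)-one, via trans-dibromolactone 27 (not isolated)
Conditions: Br2, CH2Cl2, 40 °C; then Et3N, 0 °C
Reagents that add atoms: bromine, BrBr
Why: Anti addition of bromine to the butenolide alkene gives 27, from which triethylamine removes the acidic α-hydrogen and expels the β-bromide, the standard bromination–dehydrobromination route to α-bromo enoates.

Step 17
Reactants: 25 9α-vinyl decalin; 28 3-bromofuran-2(5H)-one
Product: 30 9α-butenolide silyl ether, via B-alkyl-9-BBN 29 (not isolated)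
Conditions: 9-BBN, THF, rt to 40 °C; then 28, PdCl2(dppf) (5 mol %), AsPh3, Cs2CO3, DMF–H2O, rt
Reagents that add atoms: none
Why: Anti-Markovnikov hydroboration of the only alkene present followed by B-alkyl Suzuki–Miyaura coupling with an α-halo enoate, under the mild carbonate and AsPh3 conditions used for α-halo enones, forms C12–C13 and brings in the complete butenolide.

Step 18
Reactants: 30 9α-butenolide silyl ether
Product: 31 8α-alcohol
Conditions: HF·pyridine, THF, 0 °C to rt
Reagents that add atoms: none
Why: Fluoride-driven Si–O cleavage in a mildly acidic medium spares the PMB ether, the hindered ester and the base-sensitive butenolide.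

Step 19
Reactants: 31 8α-alcohol
Product: 32 8-ketone with 9α side chain
Conditions: DMP, CH2Cl2, rt
Reagents that add atoms: none
Why: Dess–Martin oxidation of the secondary alcohol is neutral and touches neither the butenolide nor the PMB ether, and it removes the temporary C8 stereocentre.

Step 20
Reactants: 32 8-ketone with 9α side chain
Product: 33 8-ketone with 9β side chain
Conditions: DBU (0.3 equiv), toluene, rt to 50 °C
Reagents that add atoms: none
Why: Base-catalysed enolisation next to the C8 ketone equilibrates the axial 9α chain to the equatorial 9β chain of the normal labdane series, while Michael addition of C9 to C14 would be a disfavoured 5-endo-trig closure and the butenolide has no stereocentre to lose.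

Step 21
Reactants: 33 8-ketone with 9β side chain
Product: 34 8(17)-methylene PMB ether
Conditions: Zn, CH2Br2, TiCl4 (reagent aged at 5 °C), THF–CH2Cl2, 0 °C to rt
Reagents that add atoms: dibromomethane, BrCBr
Why: Lombardo methylenation, whose non-basic zinc–titanium gem-dimetallic reagent converts hindered enolisable ketones into methylene compounds without epimerisation and leaves esters and lactones alone.

Step 22
Reactants: 34 8(17)-methylene PMB ether
Product: 35 methyl 20-hydroxylabda-8(17),13-dien-16,15-olid-19-oate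
Conditions: DDQ, CH2Cl2–pH 7 buffer, 0 °C
Reagents that add atoms: none
Why: Oxidative PMB cleavage by DDQ through the benzylic oxocarbenium ion leaves both alkenes alone, and the cold neutral medium keeps the freed C20 hydroxyl from lactonising onto the 1,3-diaxial C19 ester before it is oxidised at once.

Step 23
Reactants: 35 methyl 20-hydroxylabda-8(17),13-dien-16,15-olid-19-oate
Product: 36 methyl 20-oxolabda-8(17),13-dien-16,15-olid-19-oate (target)
Conditions: DMP, CH2Cl2, 0 °C to rt
Reagents that add atoms: none
Why: Dess–Martin oxidation of the neopentyl primary alcohol gives the non-enolisable C20 aldehyde under neutral conditions that disturb no stereocentre.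

Compound list
1 | methyl 2-oxocyclohexane-1-carboxylate | COC(=O)C1CCCCC1=O | starting material
2 | methyl (1S)-1-methyl-2-oxocyclohexane-1-carboxylate | COC(=O)[C@@]1(C)CCCCC1=O | intermediate
3 | {[(3R)-2-bromo-3-(methoxycarbonyl)-3-methylcyclohex-1-en-1-yl]methylidene}dimethylammonium bromide (not isolated) | COC(=O)[C@@]1(C)CCCC(C=[N+](C)C)=C1Br.[Br-] | intermediate
4 | methyl (1R)-2-bromo-3-formyl-1-methylcyclohex-2-ene-1-carboxylate (same spatial C4 as in 2; the descriptor changes because Br outranks O) | COC(=O)[C@@]1(C)CCCC(C=O)=C1Br | intermediate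
5 | methyl (1R)-2-bromo-3-(hydroxymethyl)-1-methylcyclohex-2-ene-1-carboxylate | COC(=O)[C@@]1(C)CCCC(CO)=C1Br | intermediate
6 | 4-methoxybenzyl chloride | COc1ccc(CCl)cc1 | starting material
7 | methyl (1R)-2-bromo-3-{[(4-methoxybenzyl)oxy]methyl}-1-methylcyclohex-2-ene-1-carboxylate | COC(=O)[C@@]1(C)CCCC(COCc2ccc(OC)cc2)=C1Br | intermediate
8 | methyl (1S)-2-formyl-3-{[(4-methoxybenzyl)oxy]methyl}-1-methylcyclohex-2-ene-1-carboxylate | COC(=O)[C@@]1(C)CCCC(COCc2ccc(OC)cc2)=C1C=O | intermediate
9 | 2,2,6-trimethyl-4H-1,3-dioxin-4-one | CC1=CC(=O)OC(C)(C)O1 | starting material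
10 | [(2,2-dimethyl-4-methylidene-4H-1,3-dioxin-6-yl)oxy]trimethylsilane | C=C1C=C(O[Si](C)(C)C)OC(C)(C)O1 | intermediate
11 | O-trimethylsilyl ether of 12 (not isolated) | COC(=O)[C@@]1(C)CCCC(COCc2ccc(OC)cc2)=C1[C@@H](O[Si](C)(C)C)CC1=CC(=O)OC(C)(C)O1 | intermediate
12 | methyl (1S)-2-[(1S)-2-(2,2-dimethyl-4-oxo-4H-1,3-dioxin-6-yl)-1-hydroxyethyl]-3-{[(4-methoxybenzyl)oxy]methyl}-1-methylcyclohex-2-ene-1-carboxylate | COC(=O)[C@@]1(C)CCCC(COCc2ccc(OC)cc2)=C1[C@@H](O)CC1=CC(=O)OC(C)(C)O1 | intermediate
13 | acylketene from 12 by loss of acetone, (6S)-carbinol retained (not isolated) | COC(=O)[C@@]1(C)CCCC(COCc2ccc(OC)cc2)=C1[C@@H](O)CC(=O)C=C=O | intermediate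
14 | methyl (1S)-2-[(1S)-1-hydroxy-5-methoxy-3,5-dioxopentyl]-3-{[(4-methoxybenzyl)oxy]methyl}-1-methylcyclohex-2-ene-1-carboxylate | COC(=O)[C@@]1(C)CCCC(COCc2ccc(OC)cc2)=C1[C@@H](O)CC(=O)CC(=O)OC | intermediate
15 | methyl (1S)-2-[(1S,3R)-1,3-dihydroxy-5-methoxy-5-oxopentyl]-3-{[(4-methoxybenzyl)oxy]methyl}-1-methylcyclohex-2-ene-1-carboxylate (syn-diol) | COC(=O)[C@@]1(C)CCCC(COCc2ccc(OC)cc2)=C1[C@@H](O)C[C@@H](O)CC(=O)OC | intermediate
16 | (3R,5S)-3,5-dihydroxy-5-[ring A cyclohexenyl]pentanoic acid, ring A as in 15 (not isolated) | COC(=O)[C@@]1(C)CCCC(COCc2ccc(OC)cc2)=C1[C@@H](O)C[C@@H](O)CC(=O)O | intermediate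
17 | methyl (1S)-2-[(2S,4R)-4-hydroxy-6-oxooxan-2-yl]-3-{[(4-methoxybenzyl)oxy]methyl}-1-methylcyclohex-2-ene-1-carboxylate (trans-4,6-lactone; key-step precursor) | COC(=O)[C@@]1(C)CCCC(COCc2ccc(OC)cc2)=C1[C@@H]1C[C@@H](O)CC(=O)O1 | intermediate
18 | dilithium C8-alkoxide C9=C11 enolate of 17 (not isolated) | COC(=O)[C@@]1(C)CCCC(COCc2ccc(OC)cc2)=C1[C@@H]1C[C@@H]([O-])C=C([O-])O1.[Li+].[Li+] | intermediate
19 | 8-O-TBS lactone TBS ketene acetal, 6-silyloxy-3,4-dihydro-2H-pyran form of 17 (not isolated) | COC(=O)[C@@]1(C)CCCC(COCc2ccc(OC)cc2)=C1[C@@H]1C[C@@H](O[Si](C)(C)C(C)(C)C)C=C(O[Si](C)(C)C(C)(C)C)O1 | intermediate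
20 | tert-butyldimethylsilyl ester of 21 (not isolated) | COC(=O)[C@@]1(C)CCC[C@@]2(COCc3ccc(OC)cc3)C1=CC[C@@H](O[Si](C)(C)C(C)(C)C)[C@H]2C(=O)O[Si](C)(C)C(C)(C)C | intermediate
21 | octalin acid, Δ5(6): 4α-CH3, 4β-CO2Me, 10β-CH2OPMB, 8α-OTBS, 9α-CO2H (9β-H); key-step product | COC(=O)[C@@]1(C)CCC[C@@]2(COCc3ccc(OC)cc3)C1=CC[C@@H](O[Si](C)(C)C(C)(C)C)[C@H]2C(=O)O | intermediate
22 | octalin alcohol, as 21 but 9α-CH2OH | COC(=O)[C@@]1(C)CCC[C@@]2(COCc3ccc(OC)cc3)C1=CC[C@@H](O[Si](C)(C)C(C)(C)C)[C@H]2CO | intermediate
23 | trans-decalin alcohol: 5α-H, 4α-CH3, 4β-CO2Me, 10β-CH2OPMB, 8α-OTBS, 9α-CH2OH | COC(=O)[C@@]1(C)CCC[C@@]2(COCc3ccc(OC)cc3)[C@H]1CC[C@@H](O[Si](C)(C)C(C)(C)C)[C@H]2CO | intermediate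
24 | as 23 but 9α-CHO | COC(=O)[C@@]1(C)CCC[C@@]2(COCc3ccc(OC)cc3)[C@H]1CC[C@@H](O[Si](C)(C)C(C)(C)C)[C@H]2C=O | intermediate
25 | as 23 but 9α-CH=CH2 (C11=C12) | COC(=O)[C@@]1(C)CCC[C@@]2(COCc3ccc(OC)cc3)[C@H]1CC[C@@H](O[Si](C)(C)C(C)(C)C)[C@H]2C=C | intermediate
26 | furan-2(5H)-one | O=C1OCC=C1 | starting material
27 | (±)-trans-3,4-dibromodihydrofuran-2(3H)-one, one enantiomer drawn (not isolated) | O=C1OC[C@@H](Br)[C@@H]1Br | intermediate
28 | 3-bromofuran-2(5H)-one | O=C1OCC=C1Br | intermediate
29 | C12 B-alkyl-9-borabicyclo[3.3.1]nonane from 25 (not isolated) | COC(=O)[C@@]1(C)CCC[C@@]2(COCc3ccc(OC)cc3)[C@H]1CC[C@@H](O[Si](C)(C)C(C)(C)C)[C@H]2CCB1C2CCCC1CCC2 | intermediate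
30 | as 23 but 9α-[2-(2-oxo-2,5-dihydrofuran-3-yl)ethyl] | COC(=O)[C@@]1(C)CCC[C@@]2(COCc3ccc(OC)cc3)[C@H]1CC[C@@H](O[Si](C)(C)C(C)(C)C)[C@H]2CCC1=CCOC1=O | intermediate
31 | 8α-alcohol from 30 | COC(=O)[C@@]1(C)CCC[C@@]2(COCc3ccc(OC)cc3)[C@H]1CC[C@@H](O)[C@H]2CCC1=CCOC1=O | intermediate
32 | 8-ketone, side chain 9α (9β-H) | COC(=O)[C@@]1(C)CCC[C@@]2(COCc3ccc(OC)cc3)[C@H]1CCC(=O)[C@H]2CCC1=CCOC1=O | intermediate
33 | 8-ketone, side chain 9β (9α-H), normal labdane configuration | COC(=O)[C@@]1(C)CCC[C@@]2(COCc3ccc(OC)cc3)[C@H]1CCC(=O)[C@@H]2CCC1=CCOC1=O | intermediate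
34 | methyl 20-[(4-methoxybenzyl)oxy]labda-8(17),13-dien-16,15-olid-19-oate | COC(=O)[C@@]1(C)CCC[C@@]2(COCc3ccc(OC)cc3)[C@H]1CCC(=C)[C@@H]2CCC1=CCOC1=O | intermediate
35 | methyl 20-hydroxylabda-8(17),13-dien-16,15-olid-19-oate | COC(=O)[C@@]1(C)CCC[C@@]2(CO)[C@H]1CCC(=C)[C@@H]2CCC1=CCOC1=O | intermediate
36 | methyl 20-oxolabda-8(17),13-dien-16,15-olid-19-oate (CNP0175906.1; 4α-CH3, 4β-CO2Me, 5α-H, 9α-H, 10β-CHO) | C=C1CC[C@@H]2[C@](C=O)(CCC[C@]2(C)C(=O)OC)[C@H]1CCC1=CCOC1=O | target

Total step count: 23. Longest linear sequence: 21 steps (1–5, 7–15, 17–23).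

Steps most likely to fail

Step 11 (key step).
- What may go wrong: the enolate may expel the C8 oxygen before both oxygens are capped. Silyl groups may scramble between O8 and the enolate oxygen. The ketene acetal may also decay before the slow shift onto the fully substituted C10 takes place.
- Fallback: no metal enolate is made at all. It sets out from 17, which is first silylated (t-BuMe2SiCl, imidazole, DMF) to the 4-silyloxy lactone F1.
- Soft enolisation follows (t-BuMe2SiOTf, Et3N, toluene, 0 °C to rt): the lactone carbonyl is O-silylated and H9 is then lost to the amine, which gives the ketene acetal.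
- The route is rejoined at 19, which is heated in the same flask and hydrolysed to 21.

Step 13.
- What may go wrong: the catalyst may fail to reach an alkene flanked by two quaternary carbons. The C19 ester or the C20 ether oxygen may also compete as directing groups, which would erode the facial selectivity.
- Fallback: stereocontrol is moved from metal coordination to a carbon radical. Hydrogen-atom-transfer hydrogenation (Mn(dpm)3, PhSiH3, t-BuOOH, i-PrOH, rt) places the first hydrogen on the open C6.
- The tertiary C5 radical then takes the second hydrogen on the α face, away from the axial C19 and C20 groups, to give the trans fusion.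
- It sets out from 22 and comes back at 23. It makes no compound outside the list (F0).

Step 7.
- What may go wrong: addition to an aldehyde wedged between quaternary C4 and a fully substituted alkene may be sluggish. The catalyst may also give poor facial selectivity if it is mismatched with C4.
- Fallback: the lactone is built by reagent-controlled allylation and metathesis instead of an aldol addition, and steps 6 to 10 fall away. It sets out from 8.
- Brown allylation with (−)-B-allyldiisopinocampheylborane (from (+)-α-pinene; Et2O, −78 °C; NaOH, H2O2) should give the (6S)-homoallylic alcohol F2.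
- Acylation (acryloyl chloride, Et3N, DMAP, CH2Cl2) gives the acrylate F3.
- Ring-closing metathesis (second-generation Grubbs catalyst RuCl2(=CHPh)(PCy3)(H2IMes), CH2Cl2, 40 °C) gives the 5,6-dihydropyran-2-one F4.
- Copper-catalysed conjugate borylation (CuCl, NaOt-Bu, DPEphos, B2pin2, MeOH, THF) adds boron to C8 anti to the C6 substituent and gives the trans-4-boryl lactone F5.
- Oxidation with retention (NaBO3·4H2O, THF–H2O) brings the route back at 17.

Further compounds
F1 | step 11 | methyl (1S)-2-[(2S,4R)-4-(tert-butyldimethylsilyloxy)-6-oxooxan-2-yl]-3-{[(4-methoxybenzyl)oxy]methyl}-1-methylcyclohex-2-ene-1-carboxylate | COC(=O)[C@@]1(C)CCCC(COCc2ccc(OC)cc2)=C1[C@@H]1C[C@@H](O[Si](C)(C)C(C)(C)C)CC(=O)O1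
F0 | step 13 | none | none
F2 | step 7 | methyl (1S)-2-[(1S)-1-hydroxybut-3-en-1-yl]-3-{[(4-methoxybenzyl)oxy]methyl}-1-methylcyclohex-2-ene-1-carboxylate | COC(=O)[C@@]1(C)CCCC(COCc2ccc(OC)cc2)=C1[C@@H](O)CC=C
F3 | step 7 | acrylate ester of F2 | COC(=O)[C@@]1(C)CCCC(COCc2ccc(OC)cc2)=C1[C@@H](OC(=O)C=C)CC=C
F4 | step 7 | methyl (1S)-3-{[(4-methoxybenzyl)oxy]methyl}-1-methyl-2-[(2S)-6-oxo-3,6-dihydro-2H-pyran-2-yl]cyclohex-2-ene-1-carboxylate | COC(=O)[C@@]1(C)CCCC(COCc2ccc(OC)cc2)=C1[C@@H]1CC=CC(=O)O1
F5 | step 7 | methyl (1S)-3-{[(4-methoxybenzyl)oxy]methyl}-1-methyl-2-[(2S,4R)-6-oxo-4-(4,4,5,5-tetramethyl-1,3,2-dioxaborolan-2-yl)oxan-2-yl]cyclohex-2-ene-1-carboxylate | COC(=O)[C@@]1(C)CCCC(COCc2ccc(OC)cc2)=C1[C@@H]1C[C@@H](B2OC(C)(C)C(C)(C)O2)CC(=O)O1
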